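**Small target.** The target barely shows: 2.1% in the autumn run after 120 s. So I follow what takes starting material away, and I begin with the protic impurity.

| flask | starting material | coupling partner | protic impurity | capture agent | remark | time |
|---|---|---|---|---|---|---|
| autumn | 0.034 M | 0.060 M | 5 mM | 0.015 M | run made earlier |  |
| summer | 0.050 M | 0.030 M | 5 mM | 0.015 M | run made earlier |  |
| alpha | 0.050 M | 0.0600 M | 5.00 mM | 0.0150 M |  | 3.0 min |
| zeta | 0.050 M | 0.0600 M | 5.00 mM | 0.0300 M |  | 3.0 min |
| gamma | 0.050 M | 0.0600 M | 5.00 mM | 0.0600 M |  | 3.0 min |

| run | time / s | starting material / % | open intermediate / % | trapped intermediate / % | target / % |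
|---|---|---|---|---|---|
| autumn | 15.0 | 96.1 | 2.5 | 0.5 | 1.1 |
| autumn | 40.0 | 93.0 | 2.3 | 1.1 | 0.7 |
| autumn | 80.0 | 87.8 | 1.9 | 2.2 | 1.3 |
| autumn | 120 | 85.1 | 1.2 | 3.4 | 2.1 |
| summer | 10.0 | 98.3 | 0.8 | 0.8 | 0.5 |
| summer | 20.0 | 95.9 | 1.8 | 0 | 0 |
| summer | 50.0 | 93.4 | 1.0 | 0.9 | 1.4 |
| summer | 120 | 89.1 | 0 | 1.8 | 2.1 |

(readings scatter by 0.5 percentage points)

1. which of these there is most of at the end, counted by the starting material in it, alpha (open intermediate / starting material / trapped intermediate / target)
2. which of these there is most of at the end, counted by the starting material in it, zeta (open intermediate / starting material / trapped intermediate / target)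
3. which of these there is most of at the end, counted by the starting material in it, gamma (open intermediate / starting material / trapped intermediate / target)
4. how much there is at the end of the one of these that leads, in percent of the starting material charged: alpha
5. how much there is at the end of the one of these that leads, in percent of the starting material charged: zeta
6. how much there is at the end of the one of these that leads, in percent of the starting material charged: gamma

- steps under discussion: starting material + protic impurity -> quenched substrate; starting material + coupling partner <-> open intermediate; 2 coupling partner -> self-condensation product; open intermediate -> target; open intermediate + capture agent -> trapped intermediate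
- no earlier run changes the charge of capture agent; that part of a forecast is a guess

**The gap.** At the last readings, the four species read leave a gap, which I take as quenched substrate: 2.79 mM in autumn and 3.50 mM in summer, from 5 mM of impurity. While [starting material] moves little, the impurity decays pseudo-first-order, so its rate integrates to an exponential. The gaps give 2.45 min in autumn and 1.66 min in summer for the quench time, the time in which the impurity falls by a factor e. Their ratio, 1.48, read through the scatter, matches the inverse ratio of [starting material], 1.47.

**The curve.** Alpha has the [starting material] of summer, so I carry the summer quench time over. Quenched substrate starts at 3.01 mM min⁻¹ and bends at the quench time, standing at 6.32% of the starting material charged. It runs toward a level of 10.0%, the whole impurity charge. At 3.0 min it reaches 8.36%. Adding the 6.70% that autumn held in the coupled species at its last reading, I commit to about 84.9% starting material for alpha. The capture agent does not enter this curve, and for zeta and gamma its effect is a guess.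

**The forecast.** It names starting material as leader, at 84% in alpha, 82% in zeta and 79% in gamma, and says “Starting material leads in all three runs”. For alpha it stands below my figure.

**The result.** The leader is starting material, at 83.8% in alpha, 82.6% in zeta and 81.3% in gamma, where trapped intermediate follows at 8.90%. The forecast holds within its margins.

    starting material + protic impurity → quenched substrate (k = 0.182 L mol⁻¹ s⁻¹)
    starting material + coupling partner ⇌ open intermediate (K = 1.80 L mol⁻¹, k = 0.0356 L mol⁻¹ s⁻¹)
    2 coupling partner → self-condensation product (k = 0.162 L mol⁻¹ s⁻¹)
    open intermediate → target (k = 0.0111 s⁻¹)
    open intermediate + capture agent → trapped intermediate (k = 1.00 L mol⁻¹ s⁻¹)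

**The neighbour.** Alpha itself holds 7.68% quenched substrate against my 8.36%. The neighbouring flask differs from alpha in its 0.0085 M of impurity, so the same quench time gives 14.2%. That flask holds 12.8% quenched substrate and 78.9% starting material.

(The data are simulated on assumed constants, noise included.)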